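# Proposed synthesis of (S)-3-(2,2-dimethylchroman-6-yl)-3-hydroxy-1-[(S)-6-hydroxy-2-(2-hydroxypropan-2-yl)-2,3-dihydrobenzofuran-5-yl]propan-1-one (19)

## The problem

The target is a β-hydroxy-dihydrochalcone: a 2,2-dimethylchroman bonded through C6 and a 6-hydroxy-2-(2-hydroxypropan-2-yl)-2,3-dihydrobenzofuran bonded through C5 are joined by a CH(OH)–CH2–C(=O) chain, with the carbinol on the chroman side and the ketone on the benzofuran side. There are two stereocentres, C2 of the dihydrofuran (S) and the carbinol carbon (S); an arene, a ketone and a methylene lie between them, so neither can control the other and each needs its own catalyst or reagent control. The carbinol is the fragile point: it is benzylic, para to the chroman oxygen and β to an aryl ketone, so acid ionises it, acid or base dehydrates it to the chalcone, the neighbouring phenol can then close a flavanone, and retro-aldol cleavage is a further exit. It therefore has to appear late and under near-neutral conditions, after the phenol has been freed. The benzofuran arene is 1,2,4,5-substituted and carries two oxygens meta to each other, one ending as ring oxygen O1 and the other as the free phenol hydrogen-bonded to the ketone, so the two must be told apart early. The tertiary alcohol sits next to the C2–O1 bond and is best carried in latent form. The enabling feature is that the hydroxyisopropyl group can be read as a hydrated isopropenyl group: C2 then becomes an allylic carbon bonded to O1, and O1 is a phenol oxygen para to the acyl group, acidic enough to act as a soft nucleophile toward a π-allyl palladium intermediate.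

## Retrosynthesis

**Carbinol C–O bond (19 ⇒ 18).** The last bond made is the carbinol C–O bond, by oxidation of the secondary benzylic pinacol boronate 18 with retention. This puts the only step that creates the fragile β-hydroxy ketone at the very end and lets it run under mild perborate conditions. The forward step must keep the configuration at carbon and leave the hydroxyaryl ketone alone.

**Phenol unmasking (18 ⇒ 17).** The MOM ether on the ketone-chelated oxygen is removed at the boronate stage, where a C–B bond stands in for the ionisable C–OH bond. The same cleavage one step later would expose the benzylic alcohol to acid. The forward step needs acid mild enough for the boronate and the tertiary alcohol.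

**C–B bond (17 ⇒ 16).** The boronate is cut back to the E-chalcone 16; a chiral copper–boryl catalyst adds boron to the β-carbon and sets the (S) centre. A direct aldol union of 10 and 15 would be two steps shorter, but there is no dependable catalyst control for an aryl methyl ketone with an electron-rich aryl aldehyde. An acyl-anion/epoxide union would need the aldehyde oxidation level and stoichiometric organolithium chemistry. The enone is flat and stable, and the asymmetric step is catalytic. C2 is too remote to influence the outcome, so the ligand must decide the face.

**Enone C=C bond (16 ⇒ 10 + 15).** Cutting Cα=Cβ gives methyl ketone 10 and 2,2-dimethylchroman-6-carbaldehyde 15, two halves of nearly equal size. Only 10 can enolise, so the Claisen–Schmidt condensation has a single course. This cut is the reason the ketone carbon is carried as an acetyl group from the first compound on; an acetyl group also tolerates the selenium, palladium and cobalt steps better than a formyl group would.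

**Chroman half (15 ⇒ 14 ⇒ 11 + 12).** The formyl group is removed from C6, the position para to the ring oxygen of 14. Chroman 14 is cut at O1–C2 and C4–C4a into phenol 11 and isoprene 12, joined by acid through the ortho-prenyl phenol 13. Both forward steps are simple electrophilic aromatic substitutions on cheap materials.

**Tertiary C–OH bond (10 ⇒ 9).** Removing water gives the isopropenyl compound 9. The forward Markovnikov hydration has only one regiochemical choice and does not touch C2. In 9, C2 is allylic.

**O1–C2 bond (9 ⇒ 8), the key cut.** Opening the allylic aryl ether gives the achiral E-configured allylic methyl carbonate 8 with a free phenol ortho to the chain. The ring and the C2 stereocentre then arise in one catalytic step, and the tether fixes which allyl terminus is attacked. Cutting C7a–O1 instead would need an aryl halide and a chiral alcohol made beforehand. An intermolecular palladium heteroannulation of a bromophenol with 12 would be shorter, but its regiochemistry is not fixed by a tether; it is kept in reserve. The forward step needs enantiocontrol from the ligand and five- over seven-membered closure.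

**Side-chain functional groups (8 ⇒ 7 ⇒ 6 ⇒ 5).** The phenol of 8 is masked as the silyl ether 7 so that the carbonate can be put on the primary alcohol of 6 alone. The allylic alcohol of 6 comes from the prenyl group of 5 by selenium dioxide oxidation of the methyl group trans to the chain, which also fixes the E geometry needed for a single allyl geometry.

**Aryl–CH2 bond and phenol differentiation (5 ⇒ 3 + 4; 3 ⇒ 2 ⇒ 1).** The prenyl group is attached by Stille coupling of aryl bromide 3 with stannane 4, which avoids the poor regiochemistry of direct C-prenylation of a resorcinol. The two phenols of the commercial bromo ketone 1 are told apart by the hydrogen bond to the acetyl group: the free one takes the temporary silyl group (2), the chelated one the MOM group (3).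

## Roads not taken

**Alternative 1:** The benzene ring of the benzofuran is cut at C5–C6 and C3a–C4. Forward, the silyl ketene acetal diene A3, built on an enantiopure 2,3-dihydrofuran, would add to the terminal ynone A2 of the chroman half. Loss of methanol and of the ketene-acetal silyl group from the cycloadduct would give arene A1 with the phenol already free and chelated.
- Merits: it is the most convergent plan. The arene, the aryl ketone and the ortho relation of ketone and phenol arise in one step, with regiochemistry set by the polarity of diene and ynone. No phenol differentiation, cross-coupling or late phenol deprotection is needed.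
- Weak points: A3 is a cyclic enol ether and a ketene acetal at once, so it is labile to water and heat, and its C2 centre is an allylic ether carbon inside the diene. A2 has a β-silyloxy group that can be lost by elimination next to the activated ynone. Both stereocentres must be set beforehand in separate fragment syntheses. The benzannulation has no close model with a bicyclic diene of this kind.
- Comparison: in convergence and protecting-group economy this road is better than the chosen one, which is linear on the benzofuran side and spends four steps on phenol protection. The chosen plan offers commercial aromatic starting materials, stable intermediates and a ring closure that is an established reaction class on this ring system.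

**Alternative 2:** The cut is the aryl–oxygen bond C7a–O1. Forward, the secondary hydroxyl of bromo diol A5 would be coupled with the ortho C–Br bond (Pd(OAc)2, a bulky biaryl di-tert-butylphosphine, Cs2CO3; or CuI with 1,10-phenanthroline) to give A4.
- Merits: the stereocentre would come from asymmetric dihydroxylation of a prenyl arene, a more predictable source of high enantiopurity than an allylic etherification. The tertiary alcohol is present from the start, so no hydration is needed. The stereocentre is not touched in the ring closure. Allylic oxidation, carbonate formation and the temporary phenol protection all disappear.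
- Weak points: palladium alkoxides of secondary alcohols can undergo β-hydride elimination. The tertiary hydroxyl competes through a six-membered closure. The precursor needs bromine and the chain ortho to each other on a ring that already carries ester and MOM ether, a pattern less directly available than that of 1. The ester of A4 must still be turned into the methyl ketone of 10.
- Comparison: up to the hydrated dihydrobenzofuran this road is of equal length or shorter and probably more secure in enantiopurity; that is conceded. The chosen plan carries the ketone oxidation level from the first compound, buys its substitution pattern, and has no β-hydride pathway in the closure.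

**Alternative 3:** The cut is in the pyran ring of the chroman, at C4–C4a and O1–C2. Forward, heating the aryl 1,1-dimethylpropargyl ether A7 would trigger a [3,3] shift, a 1,5-hydrogen shift and an oxa-6π electrocyclisation to give chromene A6.
- Merits: the cascade is one of the most reliable ring syntheses in this field and needs no catalyst. It has no regiochemical question, because the para position is occupied and the two ortho positions are equivalent. A chromene congener would come from the same intermediate.
- Weak points: the target is a chroman, so A6 would still need hydrogenation of its C3–C4 alkene next to a benzylic C–O bond that is open to hydrogenolysis. The cascade needs well above 100 °C on a substrate with a β-silyloxy ketone that can eliminate to the enone. It comes late, on the most valuable material. It solves neither stereocentre.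
- Comparison: as a single reaction it is more dependable than any step of the chosen route, and for a chromene target it would be the first choice. For the saturated ring the chosen plan reaches the chroman in two early steps from 11 and 12 and keeps heat and hydrogen away from the aldol unit.

Key step: step 7

Assumption: the sense of induction of the (S,S) diphosphine in step 7 and of the (R,Sp) ferrocenyl diphosphine in step 12 is taken by analogy with closely related substrates; both ligands are sold as both mirror images, and the antipode is used if the first batch shows the opposite sense.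

## Route

Step 1
Reactants: 1 1-(5-bromo-2,4-dihydroxyphenyl)ethanone
Product: 2 1-[5-bromo-4-(tert-butyldimethylsilyloxy)-2-hydroxyphenyl]ethanone
Conditions: TBSCl (1.05 equiv), imidazole, CH2Cl2, 0 °C
Reagents that add atoms: tert-butyldimethylsilyl chloride, CC(C)(C)[Si](C)(C)Cl
Why: Selective phenol silylation; the 2-hydroxyl is locked in a hydrogen bond to the acetyl carbonyl, so only the more acidic, unchelated 4-hydroxyl should react with one equivalent of silyl chloride.

Step 2
Reactants: 2 1-[5-bromo-4-(tert-butyldimethylsilyloxy)-2-hydroxyphenyl]ethanone
Product: 3 1-[5-bromo-4-(tert-butyldimethylsilyloxy)-2-(methoxymethoxy)phenyl]ethanone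
Conditions: MOMCl (3 equiv), iPr2NEt, CH2Cl2, 0 °C to reflux
Reagents that add atoms: chloromethyl methyl ether, COCCl
Why: Acetal-type O-alkylation of the chelated phenol, which needs excess reagent and warming; the amine base leaves the aryl silyl ether intact, and the MOM ether will withstand the later tin, selenium, palladium, cobalt and hydroxide steps.

Step 3
Reactants: 3 1-[5-bromo-4-(tert-butyldimethylsilyloxy)-2-(methoxymethoxy)phenyl]ethanone; 4 tributyl(3-methylbut-2-enyl)stannane
Product: 5 1-[4-(tert-butyldimethylsilyloxy)-2-(methoxymethoxy)-5-(3-methylbut-2-enyl)phenyl]ethanone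
Conditions: Pd(PPh3)4 (5 mol %), toluene, 110 °C
Reagents that add atoms: none
Why: Stille coupling; reductive elimination from the aryl(allyl)palladium intermediate should occur at the less hindered allyl terminus and give the linear prenyl arene, and the neutral, fluoride-free conditions spare the aryl silyl ether and the ketone.

Step 4
Reactants: 5 1-[4-(tert-butyldimethylsilyloxy)-2-(methoxymethoxy)-5-(3-methylbut-2-enyl)phenyl]ethanone
Product: 6 1-[4-(tert-butyldimethylsilyloxy)-5-[(E)-4-hydroxy-3-methylbut-2-enyl]-2-(methoxymethoxy)phenyl]ethanone
Conditions: SeO2 (cat.), t-BuOOH, CH2Cl2, rt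
Reagents that add atoms: selenium dioxide, O=[Se]=O; tert-butyl hydroperoxide, CC(C)(C)OO
Why: Selenium dioxide allylic oxidation (ene reaction at the more substituted alkene carbon, then [2,3]-sigmatropic shift), which for a prenyl group should oxidise the methyl group trans to the chain and so give the (E)-allylic alcohol; catalytic selenium with the hydroperoxide limits over-oxidation to the enal, and the acetyl methyl group is not attacked at room temperature.

Step 5
Reactants: 6 1-[4-(tert-butyldimethylsilyloxy)-5-[(E)-4-hydroxy-3-methylbut-2-enyl]-2-(methoxymethoxy)phenyl]ethanone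
Product: 7 (E)-4-[5-acetyl-2-(tert-butyldimethylsilyloxy)-4-(methoxymethoxy)phenyl]-2-methylbut-2-enyl methyl carbonate
Conditions: ClCO2Me, pyridine, CH2Cl2, 0 °C
Reagents that add atoms: methyl chloroformate, COC(=O)Cl
Why: O-Acylation of the primary allylic alcohol; both phenol oxygens are capped, so the carbonate can form only where the leaving group is wanted.

Step 6
Reactants: 7 (E)-4-[5-acetyl-2-(tert-butyldimethylsilyloxy)-4-(methoxymethoxy)phenyl]-2-methylbut-2-enyl methyl carbonate
Product: 8 (E)-4-[5-acetyl-2-hydroxy-4-(methoxymethoxy)phenyl]-2-methylbut-2-enyl methyl carbonate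
Conditions: TBAF, AcOH, THF, 0 °C
Reagents that add atoms: none
Why: Fluoride cleavage of an aryl silyl ether activated by the para ketone; acetic acid keeps the phenol protonated so that the allylic carbonate is neither displaced nor hydrolysed, and the MOM ether is inert to fluoride.

Step 7
Reactants: 8 (E)-4-[5-acetyl-2-hydroxy-4-(methoxymethoxy)phenyl]-2-methylbut-2-enyl methyl carbonate
Product: 9 (S)-1-[6-(methoxymethoxy)-2-(prop-1-en-2-yl)-2,3-dihydrobenzofuran-5-yl]ethanone
Conditions: Pd2(dba)3·CHCl3 (2.5 mol %), N,N′-[(1S,2S)-cyclohexane-1,2-diyl]bis[2-(diphenylphosphino)benzamide] (7.5 mol %), AcOH (1 equiv), CH2Cl2, rt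
Reagents that add atoms: none
Why: Zerovalent palladium formed from Pd2(dba)3 and the diphosphine ionises the allylic carbonate with loss of CO2 and methoxide, which deprotonates the phenol. The resulting syn π-allyl palladium complex has an unsubstituted CH2 terminus, so through its η1 form the metal changes faces faster than the ring closes (acetic acid supports this equilibration) and the chiral ligand pocket decides which diastereomeric complex cyclises. The phenoxide attacks the internal allyl terminus anti to palladium and forms O1–C2 in a 5-exo closure; attack at the CH2 terminus would be a 7-endo closure and is not expected. The closest known reaction type is the asymmetric Tsuji–Trost allylic etherification of phenols, which has been used to close 2-alkenyl chromans and 2-isopropenyl-2,3-dihydrobenzofurans from E-configured 2-methylbut-2-enyl carbonates. The only new stereocentre, C2, is set by the (S,S) ligand, that is by catalyst control. The step needs enantioselectivity (ligand), ring-size selectivity (kinetic preference for the five-membered ring) and chemoselectivity for one oxygen. The substrate secures the last point: the only free hydroxyl is ortho to the chain and para to the acetyl group, hence acidic and a good soft nucleophile, while the other oxygen is MOM-protected and para to the chain. The E geometry fixed in step 4 gives a single allyl geometry, which matters because geometric isomers can lead to opposite enantiomers.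

Step 8
Reactants: 9 (S)-1-[6-(methoxymethoxy)-2-(prop-1-en-2-yl)-2,3-dihydrobenzofuran-5-yl]ethanone
Product: 10 (S)-1-[2-(2-hydroxypropan-2-yl)-6-(methoxymethoxy)-2,3-dihydrobenzofuran-5-yl]ethanone
Conditions: Co(acac)2 (20 mol %), PhSiH3, O2 (1 atm), THF, rt
Reagents that add atoms: dioxygen, O=O
Why: Mukaiyama hydration; hydrogen-atom transfer from a cobalt hydride to the 1,1-disubstituted alkene gives the tertiary radical, which is trapped by O2 and reduced by the silane to the Markovnikov alcohol. C2 is not involved, so its configuration is kept (the descriptor stays S), and ketone and MOM ether are inert.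

Step 9
Reactants: 11 phenol; 12 isoprene
Product: 14 2,2-dimethylchroman, via 2-(3-methylbut-2-enyl)phenol 13 (not isolated)
Conditions: Amberlyst 15, THF, 65 °C, phenol in excess
Reagents that add atoms: none
Why: Acid-catalysed Friedel–Crafts ortho-prenylation followed by Markovnikov addition of the phenol oxygen to the protonated prenyl alkene, which closes the six-membered ring; excess phenol limits double alkylation.

Step 10
Reactants: 14 2,2-dimethylchroman
Product: 15 2,2-dimethylchroman-6-carbaldehyde
Conditions: Cl2CHOMe, TiCl4, CH2Cl2, 0 °C; then H2O
Reagents that add atoms: dichloromethyl methyl ether, COC(Cl)Cl; water, O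
Why: Rieche formylation; the TiCl4-activated dichloromethyl ether should attack para to the ring oxygen (C6), the ortho position C8 being more hindered, and aqueous work-up hydrolyses the chloro ether to the aldehyde.

Step 11
Reactants: 10 (S)-1-[2-(2-hydroxypropan-2-yl)-6-(methoxymethoxy)-2,3-dihydrobenzofuran-5-yl]ethanone; 15 2,2-dimethylchroman-6-carbaldehyde
Product: 16 (E)-3-(2,2-dimethylchroman-6-yl)-1-[(S)-2-(2-hydroxypropan-2-yl)-6-(methoxymethoxy)-2,3-dihydrobenzofuran-5-yl]prop-2-en-1-one
Conditions: KOH, EtOH, rt
Reagents that add atoms: none
Why: Claisen–Schmidt condensation; only the methyl ketone can enolise, and dehydration of the aldol gives the conjugated (E)-enone. The MOM ether keeps the ortho oxygen from closing a flavanone, and C2 carries no acidic hydrogen.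

Step 12
Reactants: 16 (E)-3-(2,2-dimethylchroman-6-yl)-1-[(S)-2-(2-hydroxypropan-2-yl)-6-(methoxymethoxy)-2,3-dihydrobenzofuran-5-yl]prop-2-en-1-one
Product: 17 (S)-3-(2,2-dimethylchroman-6-yl)-1-[(S)-2-(2-hydroxypropan-2-yl)-6-(methoxymethoxy)-2,3-dihydrobenzofuran-5-yl]-3-(4,4,5,5-tetramethyl-1,3,2-dioxaborolan-2-yl)propan-1-one
Conditions: CuCl (5 mol %), NaOt-Bu (10 mol %), (R)-1-[(Sp)-2-(diphenylphosphino)ferrocenyl]ethyldicyclohexylphosphine (6 mol %), B2pin2 (1.2 equiv), MeOH (2 equiv), THF, rt
Reagents that add atoms: bis(pinacolato)diboron, CC1(C)OB(OC1(C)C)B1OC(C)(C)C(C)(C)O1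
Why: Copper-catalysed enantioselective conjugate borylation, an established reaction of chalcones; the ligated copper–boryl species adds boron to the β-carbon and methanol protonates the copper enolate. The new C–B stereocentre is set by the chiral diphosphine, since C2 is too remote to influence the face.

Step 13
Reactants: 17 (S)-3-(2,2-dimethylchroman-6-yl)-1-[(S)-2-(2-hydroxypropan-2-yl)-6-(methoxymethoxy)-2,3-dihydrobenzofuran-5-yl]-3-(4,4,5,5-tetramethyl-1,3,2-dioxaborolan-2-yl)propan-1-one
Product: 18 (S)-3-(2,2-dimethylchroman-6-yl)-1-[(S)-6-hydroxy-2-(2-hydroxypropan-2-yl)-2,3-dihydrobenzofuran-5-yl]-3-(4,4,5,5-tetramethyl-1,3,2-dioxaborolan-2-yl)propan-1-one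
Conditions: HCl (1 M in MeOH), THF, rt
Reagents that add atoms: none
Why: Acid-catalysed acetal cleavage; a MOM ether ortho to a ketone is among the most labile of its kind. The step is placed here because a C–B bond cannot ionise or eliminate as the later benzylic alcohol would, and the pinacol boronate and the tertiary alcohol should tolerate dilute methanolic acid.

Step 14
Reactants: 18 (S)-3-(2,2-dimethylchroman-6-yl)-1-[(S)-6-hydroxy-2-(2-hydroxypropan-2-yl)-2,3-dihydrobenzofuran-5-yl]-3-(4,4,5,5-tetramethyl-1,3,2-dioxaborolan-2-yl)propan-1-one
Product: 19 (S)-3-(2,2-dimethylchroman-6-yl)-3-hydroxy-1-[(S)-6-hydroxy-2-(2-hydroxypropan-2-yl)-2,3-dihydrobenzofuran-5-yl]propan-1-one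
Conditions: NaBO3·4H2O (3 equiv), THF/H2O (1:1), 0 °C to rt
Reagents that add atoms: sodium perborate (waters of crystallisation omitted), [Na+].[Na+].O[B-]1(O)OO[B-](O)(O)OO1
Why: Boronate oxidation; the peroxide adds to boron and carbon migrates from boron to oxygen with retention, so the (S) boronate should give the (S) alcohol. Perborate is only mildly basic, which should keep dehydration and peroxide attack on the chelated hydroxyaryl ketone slow relative to C–B oxidation.

## Compound list

1 | 1-(5-bromo-2,4-dihydroxyphenyl)ethanone | CC(=O)c1cc(Br)c(O)cc1O | starting material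
2 | 1-[5-bromo-4-(tert-butyldimethylsilyloxy)-2-hydroxyphenyl]ethanone | CC(=O)c1cc(Br)c(O[Si](C)(C)C(C)(C)C)cc1O | intermediate
3 | 1-[5-bromo-4-(tert-butyldimethylsilyloxy)-2-(methoxymethoxy)phenyl]ethanone | CC(=O)c1cc(Br)c(O[Si](C)(C)C(C)(C)C)cc1OCOC | intermediate
4 | tributyl(3-methylbut-2-enyl)stannane | CCCC[Sn](CCCC)(CCCC)CC=C(C)C | starting material
5 | 1-[4-(tert-butyldimethylsilyloxy)-2-(methoxymethoxy)-5-(3-methylbut-2-enyl)phenyl]ethanone | CC(C)=CCc1cc(C(C)=O)c(OCOC)cc1O[Si](C)(C)C(C)(C)C | intermediate
6 | 1-[4-(tert-butyldimethylsilyloxy)-5-[(E)-4-hydroxy-3-methylbut-2-enyl]-2-(methoxymethoxy)phenyl]ethanone | OC/C(C)=C/Cc1cc(C(C)=O)c(OCOC)cc1O[Si](C)(C)C(C)(C)C | intermediate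
7 | (E)-4-[5-acetyl-2-(tert-butyldimethylsilyloxy)-4-(methoxymethoxy)phenyl]-2-methylbut-2-enyl methyl carbonate | COC(=O)OC/C(C)=C/Cc1cc(C(C)=O)c(OCOC)cc1O[Si](C)(C)C(C)(C)C | intermediate
8 | (E)-4-[5-acetyl-2-hydroxy-4-(methoxymethoxy)phenyl]-2-methylbut-2-enyl methyl carbonate | COC(=O)OC/C(C)=C/Cc1cc(C(C)=O)c(OCOC)cc1O | intermediate
9 | (S)-1-[6-(methoxymethoxy)-2-(prop-1-en-2-yl)-2,3-dihydrobenzofuran-5-yl]ethanone | CC(=O)c1cc2c(cc1OCOC)O[C@H](C(C)=C)C2 | intermediate
10 | (S)-1-[2-(2-hydroxypropan-2-yl)-6-(methoxymethoxy)-2,3-dihydrobenzofuran-5-yl]ethanone | CC(=O)c1cc2c(cc1OCOC)O[C@H](C(C)(C)O)C2 | intermediate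
11 | phenol | Oc1ccccc1 | starting material
12 | isoprene | C=CC(C)=C | starting material
13 | 2-(3-methylbut-2-enyl)phenol | CC(C)=CCc1ccccc1O | intermediate
14 | 2,2-dimethylchroman | CC1(C)CCc2ccccc2O1 | intermediate
15 | 2,2-dimethylchroman-6-carbaldehyde | CC1(C)CCc2cc(C=O)ccc2O1 | intermediate
16 | (E)-3-(2,2-dimethylchroman-6-yl)-1-[(S)-2-(2-hydroxypropan-2-yl)-6-(methoxymethoxy)-2,3-dihydrobenzofuran-5-yl]prop-2-en-1-one | CC1(C)CCc2cc(/C=C/C(=O)c3cc4c(cc3OCOC)O[C@H](C(C)(C)O)C4)ccc2O1 | intermediate
17 | (S)-3-(2,2-dimethylchroman-6-yl)-1-[(S)-2-(2-hydroxypropan-2-yl)-6-(methoxymethoxy)-2,3-dihydrobenzofuran-5-yl]-3-(4,4,5,5-tetramethyl-1,3,2-dioxaborolan-2-yl)propan-1-one | CC1(C)CCc2cc([C@@H](B5OC(C)(C)C(C)(C)O5)CC(=O)c3cc4c(cc3OCOC)O[C@H](C(C)(C)O)C4)ccc2O1 | intermediate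
18 | (S)-3-(2,2-dimethylchroman-6-yl)-1-[(S)-6-hydroxy-2-(2-hydroxypropan-2-yl)-2,3-dihydrobenzofuran-5-yl]-3-(4,4,5,5-tetramethyl-1,3,2-dioxaborolan-2-yl)propan-1-one | CC1(C)CCc2cc([C@@H](B5OC(C)(C)C(C)(C)O5)CC(=O)c3cc4c(cc3O)O[C@H](C(C)(C)O)C4)ccc2O1 | intermediate
19 | (S)-3-(2,2-dimethylchroman-6-yl)-3-hydroxy-1-[(S)-6-hydroxy-2-(2-hydroxypropan-2-yl)-2,3-dihydrobenzofuran-5-yl]propan-1-one | CC1(C)CCc2cc([C@@H](O)CC(=O)c3cc4c(cc3O)O[C@H](C(C)(C)O)C4)ccc2O1 | target

## Step count and risks

Total step count: 14. Longest linear sequence: 12 steps (steps 1–8 and 11–14, from 1 to 19); the chroman branch contributes 2 steps (9 and 10) before the union in step 11. Aldehyde 15 is also a catalogue compound; buying it would shorten the route to 12 steps.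

**Step 7 (key step).** The most likely failure is insufficient enantioselectivity. The 5-exo closure by an acidic phenoxide is fast, and if it outruns face exchange of the π-allyl complex, the outcome falls back on the facial selectivity of ionisation. The sense of induction could also be opposite to the one assumed. Proton loss from the allyl complex to a diene is a minor competing path. Fallback: the route is left at 3. Buffered fluoride frees the phenol to give 1-[5-bromo-4-hydroxy-2-(methoxymethoxy)phenyl]ethanone F1. An enantioselective palladium heteroannulation of this ortho-bromophenol with isoprene 12 (zerovalent palladium with a chiral sulfinamide monophosphine, K2CO3, toluene, 80 °C) then reaches the same π-allyl intermediate by carbopalladation of the diene and closes it to 9. The route is rejoined at 9, and steps 3 to 6 are bypassed.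

**Step 14.** The free hydroxyaryl ketone may suffer peroxide attack at the carbonyl with aryl migration (Dakin-type oxidation), or the new aldol may dehydrate under the mildly basic conditions and cyclise through the phenol. Fallback: the order of the last two steps is inverted. Starting from 17, perborate oxidation with the MOM ether in place gives (S)-3-(2,2-dimethylchroman-6-yl)-3-hydroxy-1-[(S)-2-(2-hydroxypropan-2-yl)-6-(methoxymethoxy)-2,3-dihydrobenzofuran-5-yl]propan-1-one F2. Its ketone-chelated MOM ether is then cleaved without protic acid by MgBr2·OEt2 in Et2O/CH2Cl2 at 0 °C, which leads to 19.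

**Step 12.** Facial selectivity may be poor or the addition slow, because the ortho-alkoxy aryl ketone is twisted out of conjugation and the β-aryl group is electron-rich. Fallback: starting from 16, a Juliá–Colonna epoxidation (poly-D-leucine, urea–H2O2, DBU, THF) gives [(2S,3R)-3-(2,2-dimethylchroman-6-yl)oxiran-2-yl][(S)-2-(2-hydroxypropan-2-yl)-6-(methoxymethoxy)-2,3-dihydrobenzofuran-5-yl]methanone F3. Reductive opening of its Cα–O bond with SmI2 (THF/MeOH, −78 °C) keeps the benzylic C–O bond and gives the protected aldol F2 of the preceding fallback. The MgBr2·OEt2 cleavage described there leads to 19.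

**Step 4.** Conversion may stall, part of the product may be over-oxidised to the enal, and the doubly activated benzylic–allylic CH2 group may compete with the methyl group. Fallback: starting from 5, cross-metathesis with methacrolein (second-generation Grubbs catalyst, (H2IMes)(PCy3)Cl2Ru=CHPh, CH2Cl2, 40 °C) exchanges the dimethyl terminus and gives (E)-4-[5-acetyl-2-(tert-butyldimethylsilyloxy)-4-(methoxymethoxy)phenyl]-2-methylbut-2-enal F4 with E geometry. NaBH4 in MeOH/CH2Cl2 at −78 °C reduces the enal in preference to the electron-rich aryl ketone and returns the route to 6.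

## Further compounds

F1 | step 7 | 1-[5-bromo-4-hydroxy-2-(methoxymethoxy)phenyl]ethanone | CC(=O)c1cc(Br)c(O)cc1OCOC
F2 | step 14 | (S)-3-(2,2-dimethylchroman-6-yl)-3-hydroxy-1-[(S)-2-(2-hydroxypropan-2-yl)-6-(methoxymethoxy)-2,3-dihydrobenzofuran-5-yl]propan-1-one | CC1(C)CCc2cc([C@@H](O)CC(=O)c3cc4c(cc3OCOC)O[C@H](C(C)(C)O)C4)ccc2O1
F3 | step 12 | [(2S,3R)-3-(2,2-dimethylchroman-6-yl)oxiran-2-yl][(S)-2-(2-hydroxypropan-2-yl)-6-(methoxymethoxy)-2,3-dihydrobenzofuran-5-yl]methanone | CC1(C)CCc2cc([C@H]5O[C@@H]5C(=O)c3cc4c(cc3OCOC)O[C@H](C(C)(C)O)C4)ccc2O1
F4 | step 4 | (E)-4-[5-acetyl-2-(tert-butyldimethylsilyloxy)-4-(methoxymethoxy)phenyl]-2-methylbut-2-enal | O=C/C(C)=C/Cc1cc(C(C)=O)c(OCOC)cc1O[Si](C)(C)C(C)(C)C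
A1 | alternative 1 | (S)-3-(tert-butyldimethylsilyloxy)-3-(2,2-dimethylchroman-6-yl)-1-[(S)-6-hydroxy-2-[2-(triethylsilyloxy)propan-2-yl]-2,3-dihydrobenzofuran-5-yl]propan-1-one | CC1(C)CCc2cc([C@@H](O[Si](C)(C)C(C)(C)C)CC(=O)c3cc4c(cc3O)O[C@H](C(C)(C)O[Si](CC)(CC)CC)C4)ccc2O1
A2 | alternative 1 | (S)-5-(tert-butyldimethylsilyloxy)-5-(2,2-dimethylchroman-6-yl)pent-1-yn-3-one | CC1(C)CCc2cc([C@@H](O[Si](C)(C)C(C)(C)C)CC(=O)C#C)ccc2O1
A3 | alternative 1 | (S)-5-[2-methoxy-2-(trimethylsilyloxy)ethenyl]-2-[2-(triethylsilyloxy)propan-2-yl]-2,3-dihydrofuran | COC(O[Si](C)(C)C)=CC1=CC[C@@H](C(C)(C)O[Si](CC)(CC)CC)O1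
A4 | alternative 2 | methyl (S)-2-(2-hydroxypropan-2-yl)-6-(methoxymethoxy)-2,3-dihydrobenzofuran-5-carboxylate | COC(=O)c1cc2c(cc1OCOC)O[C@H](C(C)(C)O)C2
A5 | alternative 2 | methyl 4-bromo-5-[(S)-2,3-dihydroxy-3-methylbutyl]-2-(methoxymethoxy)benzoate | COC(=O)c1cc(C[C@H](O)C(C)(C)O)c(Br)cc1OCOC
A6 | alternative 3 | (S)-3-(tert-butyldimethylsilyloxy)-3-(2,2-dimethyl-2H-chromen-6-yl)-1-[(S)-6-(methoxymethoxy)-2-[2-(triethylsilyloxy)propan-2-yl]-2,3-dihydrobenzofuran-5-yl]propan-1-one | CC1(C)C=Cc2cc([C@@H](O[Si](C)(C)C(C)(C)C)CC(=O)c3cc4c(cc3OCOC)O[C@H](C(C)(C)O[Si](CC)(CC)CC)C4)ccc2O1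
A7 | alternative 3 | (S)-3-(tert-butyldimethylsilyloxy)-1-[(S)-6-(methoxymethoxy)-2-[2-(triethylsilyloxy)propan-2-yl]-2,3-dihydrobenzofuran-5-yl]-3-[4-(2-methylbut-3-yn-2-yloxy)phenyl]propan-1-one | C#CC(C)(C)Oc1ccc([C@@H](O[Si](C)(C)C(C)(C)C)CC(=O)c2cc3c(cc2OCOC)O[C@H](C(C)(C)O[Si](CC)(CC)CC)C3)cc1
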